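Can the flask bring the excess of right-handed substrate over left-handed substrate to 98 % by 4.0 h?

all flasks: left-handed substrate 0.50 M; right-handed substrate 0.50 M

| charge | partner | free catalyst | impurity | remark | time |
|---|---|---|---|---|---|
| winter | 3 equiv | 2.5 mol% | 3.8 mM | run made earlier |  |
| midnight | 3 equiv | 10 mol% | 3.8 mM | run made earlier |  |
| autumn | 3 equiv | 5 mol% | 1.9 mM | run made earlier |  |
| flask | 3.00 equiv | 5 mol% | 3.8 mM |  | 4.0 h |

| run | time / h | right-handed substrate / % | left-handed substrate / % |
|---|---|---|---|
| winter | 0.200 | 37 | 21 |
| winter | 0.333 | 34 | 16 |
| winter | 0.667 | 29 | 5 |
| winter | 1.33 | 19 | 2 |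
| winter | 2.50 | 16 | 1 |
| midnight | 0.500 | 6 | 0 |
| midnight | 1.00 | 1 | 0 |
| midnight | 1.33 | 2 | 1 |
| midnight | 2.00 | 1 | 1 |
| midnight | 2.50 | 0 | 1 |
| autumn | 0.500 | 15 | 0 |
| autumn | 1.00 | 5 | 0 |
| autumn | 1.33 | 8 | 0 |
| autumn | 2.00 | 3 | 0 |
| autumn | 2.50 | 4 | 1 |

(each reading ± 1.5 percentage points)

- whether the excess of right-handed substrate over left-handed substrate among what is left of the two reaches 98 % by 4.0 h (no / yes)
- the highest excess of right-handed substrate over left-handed substrate among what is left of the two up to 4.0 h

- free catalyst is single-handed; left-handed substrate and right-handed substrate are mirror images of each other, charged as a racemate, each of them at the stated concentration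

The target looks out of proportion to the selectivity. In the winter run at 0.333 h, the logarithmic loss of left-handed substrate over that of right-handed substrate, the selectivity factor s, reads 2.95, yet the flask is asked for 98 %.

Reckoning: if the two substrates start from equal charges and each is lost in proportion to its own concentration, with the same catalyst and partner, then c(left-handed substrate)/c(right-handed substrate) equals the surviving fraction of right-handed substrate raised to the power s minus one. A modest s can therefore give a high excess, but the excess is paid for in conversion. The price is the needed remainder, the share of right-handed substrate at which the wanted excess falls due: 4.76 % of the two charged.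

Can the flask get there with the free catalyst it has? Suppose each impurity molecule removes one free catalyst. The flask then has 21.2 mM working, against 23.1 mM in the autumn run. Scaling the logarithmic loss of right-handed substrate in the autumn run's last two readings by that ratio puts the flask's right-handed substrate near 4.36 % at those times, below the needed remainder, though narrowly given the scatter. This reckoning says yes.

The forecast says no, with a top of 96 %: “This is within noise, so it is a judgment call”.

The flask gives yes, with a top of 99.2 %.

    partner + free catalyst + left-handed substrate → free catalyst + left-handed product (k = 0.130 M⁻² s⁻¹)
    partner + free catalyst + right-handed substrate → free catalyst + right-handed product (k = 0.0430 M⁻² s⁻¹)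
    partner + free catalyst → spent catalyst A (k = 3.10 × 10⁻⁴ M⁻¹ s⁻¹)
    free catalyst + impurity → spent catalyst B (k = 620 M⁻¹ s⁻¹)

The flask reaches 98 % at 2.05 h, with right-handed substrate at 5.16 % of the two charged, against the needed remainder of 4.76 %. The winter run's right-handed substrate last read 16 % at 2.50 h, above that remainder, and at that reading the rule gives an excess of 80.4 %.

The numbers in the tables were generated by integration with constants of no real substance, and the scatter is random.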